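Readings and results are calculated with made-up constants.

Count turnovers. You have one flask, followed so far and asked about again later:

| setting | alpha | flask |
|---|---|---|
| substrate | 10 mM | 10 mM |
| reagent | 1.5 equiv (fed, over 8.0 s) | 1.50 equiv (fed, over 8.0 s) |
| free catalyst | 2 mol% | 2 mol% |
| remark | the very flask that is asked about, followed so far |  |
| time |  | 2.0 min |

- alpha (time / s: target / %, over-reaction product / %): 10.0: 2.5, 0.1; 12.0: 3.0, 0; 25.0: 3.6, 0.4; 60.0: 11.6, 0

(scatter of a reading: 1 percentage point)

- on the list of suspects stand: substrate + free catalyst -> catalyst intermediate A; reagent + catalyst intermediate A -> catalyst intermediate B; catalyst intermediate B -> by-product + catalyst intermediate C; catalyst intermediate C -> free catalyst + target; reagent + free catalyst + target -> free catalyst + over-reaction product; target + by-product -> side product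

- the target in the flask at 2.0 min, as a percentage of the substrate charged
- the over-reaction product in the flask at 2.0 min, as a percentage of the substrate charged
- concentration of by-product at 2.0 min, in mM

On the list of suspects, substrate and reagent enter the catalyst through intermediates A and B, by-product leaves, and intermediate C releases target and free catalyst. One turnover therefore takes one substrate and one reagent. Reagent is charged at 1.50 equiv, more than the substrate, so for turnovers substrate is the limiting reagent.

The bench rule is a straight line. From 10.0 s to 60.0 s, the target gain, divided by the seconds between and by the catalyst loading, gives 0.0910 /s. This is the turnover rate: target made per catalyst per second, read with the scatter of the readings.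

By my reckoning, each catalyst makes 10.9 turnovers by 2.0 min, while the substrate charge holds 50.0 per catalyst. Their ratio is 0.218 here; the border lies at one, and this ratio is less, so I keep the line. It gives 21.8 % target and, at one by-product per turnover, 2.18 mM by-product. As the ratio nears one, the line stops working, since it counts on substrate that has been used.

The forecast gives 22 % target (17 % to 28 %), 0.5 % over-reaction product (0 % to 2.5 %) and 2.4 mM by-product (1.8 mM to 3.1 mM), holding that “the target grows almost linearly”. My by-product figure is lower than its figure.

The flask gives 18.9 % target, 3.91 % over-reaction product and 2.30 mM by-product, with 71 % of the substrate left. So this flask has used 29.0 % of its substrate, more than the 21.8 % of the line.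

    substrate + free catalyst → catalyst intermediate A (k = 21.0 /M/s)
    reagent + catalyst intermediate A → catalyst intermediate B (k = 95.0 /M/s)
    catalyst intermediate B → by-product + catalyst intermediate C (k = 1.10 /s)
    catalyst intermediate C → free catalyst + target (k = 1.10 /s)
    reagent + free catalyst + target → free catalyst + over-reaction product (k = 1600 /M²/s)
    target + by-product → side product (k = 2.50 /M/s)

The neighbouring flask has 8 mol% of free catalyst, and there the same reckoning gives a ratio of 0.874, close to the border. At 2.00 min, that neighbour has used 78.2 % of its substrate, less than the line says. Its target is 25.6 %, its over-reaction product 23.1 % and its by-product 4.90 mM. Side product holds the most of that neighbour's substrate, at 28.3 %.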